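- west: solid substrate 1.6 M; the very flask that is asked about, followed so far
- flask: solid substrate 1.6 M; time 1.0 h

- west (time / min: target / %, solid substrate / %): 6.00: 1.4, 96.7; 12.0: 1.5, 93.3; 20.0: 4.2, 88.4; 25.0: 5.0, 85.6; 30.0: 6.6, 83.4

(readings scatter by 0.5 percentage points)

- as a solid, counted per litre of solution: solid substrate
- at the start none of the solid substrate is in solution

- autumn: doubling the solubility of the solid substrate, all else as stated
- winter: doubling the dissolution coefficient of the solid substrate, all else as stated

* the target standing at 1.0 h, as a percentage of the solid substrate charged
* the change that raises the amount of target at 1.0 h, in percent of the solid substrate charged most ("none" if none brings more than 2 percentage points) (autumn / winter / none)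
* amount of target at 1.0 h, in percent of the solid substrate charged, after winter

1. 10.0 % of the charge is neither solid nor target at the last reading of the west run, which is this flask followed to 30.0 min. I call this the gap.

2. I assume that target grows out of the gap, so I take the target at 30.0 min and divide it by the gap added up over the minutes between readings. That gives a take-up of 0.0393 min⁻¹, read from noisy readings.

3. At the early end the gap is empty, since none of the solid substrate is in solution at the start. At the late end I assume the gap holds at its last reading, a quasi-steady state. Take-up times gap is then the target line, the steady rise of target as a fraction of the charge per minute: 0.00393 min⁻¹.

4. Joined to the last reading, the line gives my estimate for this flask: 18.4 % at 1.0 h.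

5. Autumn and winter look nearly the same at first. If the solid's loss goes as coefficient times room under the solubility, each doubles the opening loss, which I read as 0.00558 min⁻¹ of the charge per minute, and makes it 0.0112 min⁻¹. Then they part: dissolved material eats into the room, autumn raises the solubility that the room is measured from, and winter keeps the old solubility. I rank autumn first.

6. The forecast gives 19 % (16.5 % to 22 %), a little above mine. It also picks autumn and gives 33 % (28 % to 38 %) after winter, noting “Doubling kd also speeds back-limitation”.

    starting material → target (k = 2.80 h⁻¹)
    starting material → side product A (k = 0.540 h⁻¹)
    starting material → side product B (k = 0.500 h⁻¹)
    solid substrate ⇌ starting material, rate k4*(cs4 - [starting material]) while solid is left; crystals form when [starting material] > cs4 (solubility = 0.620 M, k = 1.00 h⁻¹)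

The flask stands at 17.8 % target. Autumn adds 18 percentage points, winter adds 13 points, and winter ends at 30.8 %. At 1.00 h starting material is made 1.01 times as fast as it is used up. From 6.99 % at 0.500 h, the target line gives this flask 18.8 % at 1.0 h. For the same flask read at 2.5 h, the line from 17.8 % gives 53.2 %, and that flask holds 51.4 %.

(All runs stem from a simulated flask from invented constants; scatter was added.)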